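All runs stem from a simulated flask for an exercise; noise was put on by code.

The amber run, with twice the protic impurity of the red flask, stood at 66 % intermediate A after 20.0 min. The red flask has so far received one portion of starting material.

the same everywhere: starting material 0.80 M (in portions, 4)
- red: partner 0.80 equiv; protic impurity 0.16 M; the very flask that is asked about, followed so far; portions every 6.0 min
- amber: partner 0.80 equiv; protic impurity 0.32 M; run made earlier; portions every 6.0 min
- flask: partner 0.800 equiv; protic impurity 0.160 M; the portions of starting material follow each other after 6.0 min, the first at the start; time 25 min

- red (time / min: target / %, intermediate A / %): 0.250: 1, 5; 0.833: 1, 6; 1.33: 0, 12; 2.00: 2, 13; 3.00: 0, 18; 4.00: 5, 12; 5.00: 0, 18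
- amber (time / min: target / %, intermediate A / %): 2.50: 1, 12; 5.00: 2, 12; 8.00: 0, 29; 10.0: 2, 29; 12.0: 2, 32; 15.0: 3, 49; 20.0: 3, 66

(readings scatter by 2 percentage points)

1. which holds at 25 min: what has brought the reaction to rest, or that it has not come to rest (it is still moving / all of the starting material has reacted / forward and back rates have come level / the partner has run out first)
2. the target standing at 25 min, as a percentage of the starting material charged
3. the intermediate A standing at 25 min, as a percentage of the starting material charged

- the reaction counts as stopped when no species that holds the starting material changes by six tenths of a point or more over the second half of the time

*What does a portion give?* In the red flask the last 3 readings of intermediate A average 16.0 % of the charge, and one portion is 25.0 %. So the capture f, intermediate A standing per starting material added so far, reads 64.0 %.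

*How firm is that mean?* Scatter puts 4.6 percentage points on it.

*But is f constant?* The amber run says perhaps not: its first two readings give 48.0 % per portion, while its last reading, with the 4 portions in, gives 66 %. So f is a mean of early readings, standing for a curve that may rise.

*Your figure for the red flask?* With the whole charge in, f gives about 64.0 % of the charge as intermediate A, give or take that error.

*And if the partner changes?* I assume that the ratio of what is not captured to what is captured equals sB, with B the partner charged, here 0.640 M, and s a constant. That defines the loss ratio 0.879 /M, a selectivity factor per molar of partner.

The forecast says it is still moving, with 5 % target and 69 % intermediate A, which is above my figure. Its ground for the end is: “Both therefore run down together in a second-order tail after the last portion”.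

The flask gives: it is still moving, with 3.05 % target and 64.2 % intermediate A. The forecast stands on all three.

    starting material + partner → intermediate C (k = 0.00393 /M/s)
    starting material ⇌ intermediate A (K = 8.99, k = 0.0107 /s)
    starting material + partner → intermediate B (k = 0.00616 /M/s)
    partner ⇌ dormant form (K = 16.0, k = 5.51 × 10⁻⁴ /s)
    intermediate B → target (k = 0.00191 /s)
    target ⇌ intermediate C (K = 16.3, k = 0.00480 /s)
    partner + protic impurity → quenched reagent (k = 0.00479 /M/s)

In the red flask intermediate A is a store, not an end point. Taking away its backward run to starting material lifts conversion of starting material from 93.2 % to 99.8 % and changes the answer on rest. My capture of 64.0 % was a figure for 25 min: left for 250 min, the same flask holds 55.7 % intermediate A.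

For the same flask with 3.20 equiv of partner, s gives a capture of 30.8 %. The computed flask holds 25.6 % intermediate A at 25 min.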